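In a one-step world each starting material becomes one target, and the rise slows just as starting material goes.

- summer: starting material 2 M; gas phase 120 mM (held); run made earlier
- flask: starting material 1.3 M; gas phase 120 mM (held); time 4.0 h

- summer (time / min: target / %): 5.00: 0.7; 15.0: 2.7; 25.0: 5.6; 40.0: 9.6; 60.0: 14.3; 80.0: 16.8

(scatter of a reading: 1 percentage point)

- the earlier runs were read with a standard deviation of 1 percentage point
- at the start none of the gas phase is in solution

- the target standing at 4.0 h, as a percentage of the starting material charged
- the change that raises the amount of target at 4.0 h, in percent of the starting material charged most ("none" if none brings more than 2 percentage points) (Saturday's / Sunday's / none)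
- amount of target at 4.0 h, in percent of the starting material charged, after Sunday's

- Saturday's: doubling the transfer coefficient of the gas phase, all else as stated
- Sunday's: doubling the saturation concentration of gas phase, all else as stated

Between 15.0 min and 60.0 min the summer run climbs steadily. The fraction of the charge turned per hour there is what I call the share rate, 0.155 h⁻¹. Drawn back, that line meets zero at 4.53 min, which I read as the delay while gas dissolves. The last stretch climbs at 0.0750 h⁻¹, about half the share rate, although target reads 14.3% of the charge at 60.0 min. So, as far as these scattered readings show, target may also be being lost.

For the flask I solve two ends. If dissolved gas stood as in summer, the share rate would hold (a pseudo-first-order picture), and 45.5% of the starting material would be used by 4.0 h. If gas instead arrived at a fixed molar rate whatever the charge, the share rate would grow with the ratio of the charges, and 93.4% would be used. I expect the flask between the two. Since target stands below what is used, I commit to the lower figure for target. Sunday's doubles the share rate at both ends, giving 70.3% at the lower one. Saturday's shortens the delay and lets dissolved gas rise faster towards an unchanged saturation, whereas Sunday's raises the saturation itself, so I choose Sunday's.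

The forecast gives 19%, best change none and 9% after Sunday's, on the ground: “More gas only pushes further past the peak.”

The flask gives 49.4%. The best change is Sunday's, worth 23 percentage points against 6.2 points for Saturday's, and it brings target to 72.3%.

    gas phase ⇌ dissolved gas, rate k1*(csat - [dissolved gas]) (kL = 0.00150 s⁻¹)
    starting material + dissolved gas → target (k = 0.00100 M⁻¹ s⁻¹)
    starting material + target → side product (k = 4.90 × 10⁻⁵ M⁻¹ s⁻¹)

The flask has used 75.1% of its starting material, above 45.5% and below 93.4%. It is not at rest at 4.0 h: 25% of the starting material remains, and target is made 3.10 times faster than it is used up. At ten times the time, 40.0 h, the flask holds no starting material (0%), dissolved gas stands at 0.120 M, and target has gained 13 points to reach 62.0%. Side product, each counting two, goes from 25.7% to 38.0%.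

For the same flask read at 1.5 h, the share rate puts the starting material used between 19.8% and 33.9%. That flask has used 32.4%, with 25.4% target and 6.98% side product.

All runs were computed for substances that don't exist; scatter was added.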